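## Retrosynthetic overview

1. Target 29 ⇐ hydrogenolysis of two benzyl ethers ⇐ double Mitsunobu esterification (inversion at C6 of each alcohol) of the unsymmetrical α-truxillic diacid 27 with two molecules of 6-epi-incarvilline 12.
2. 12 ⇐ ketone 11 ⇐ one-face hydrogenation (relayed from a CBS-set carbinol) of the achiral dienone 7 ⇐ allenic Pauson–Khand (2+2+1) reaction of the open-chain carbamate 6 with CO. This forms C4a–C7a, C5–C6 and C6–C7 and closes the piperidine and cyclopentane rings in one operation (cyclopenta[c]pyridine numbering: C1, N2, C3, C4, C4a, C5, C6, C7, C7a).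
3. Enabling feature: the oxygenated C6 lies between the C5 methylene and the methyl-bearing C7 (a CO carbon between an allene terminus and a methyl-alkyne carbon). H4, H4a and H7a sit on one face of the cis-fused six/five ring pair, the mark of a flat C4=C4a–C7a=C7 diene hydrogenated from one side; C7 is enolisable and C6 is set last.
4. 27 ⇐ trans-cyclobutane-1,3-dicarboxylic acid monoester 16 by two palladium-catalysed C–H arylations. The first is enantioselective and directed by an N-aryl amide on one carboxyl; the second is directed by a bidentate anilide on the other carboxyl and places the aryl groups trans (1α,2α,3β,4β).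
5. Ring order: piperidine and cyclopentane together in step 4 (made once, used twice); the cyclobutane and the arenes are bought and only substituted.

Key step: step 4

Assumption: trans acid 16 is taken as a commercial building block, and the ligand of step 11 is used as whichever antipode (both derive from tert-leucine) activates the methylene that leads to 21, the sense being confirmed by correlation.

## Route

Step 1
Reactants: 1 but-2-yn-1-amine hydrochloride; 2 methyl chloroformate
Product: 3 methyl but-2-yn-1-ylcarbamate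
Conditions: Et3N, CH2Cl2, 0 °C to rt
Reagents that add atoms: none
Why: Schotten–Baumann-type N-acylation of the liberated primary amine by the chloroformate should give the carbamate cleanly; no stereocentre is formed.

Step 2
Reactants: 3 methyl but-2-yn-1-ylcarbamate; 4 1,4-dichlorobut-2-yne (excess)
Product: 5 methyl (but-2-yn-1-yl)(4-chlorobut-2-yn-1-yl)carbamate
Conditions: NaH, DMF, 0 °C to rt
Reagents that add atoms: none
Why: SN2 N-alkylation of the sodium carbamate at one propargylic chloride, with the excess of the symmetrical dichloride suppressing double alkylation; no stereocentre is formed.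

Step 3
Reactants: 5 methyl (but-2-yn-1-yl)(4-chlorobut-2-yn-1-yl)carbamate
Product: 6 methyl (but-2-yn-1-yl)(2-methylbuta-2,3-dien-1-yl)carbamate
Conditions: MeMgBr, CuBr·SMe2 (10 mol %), THF, −40 to 0 °C
Reagents that add atoms: methylmagnesium bromide, C[Mg]Br
Why: copper-catalysed SN2′ substitution of a primary propargylic chloride by a methyl Grignard reagent should deliver the methyl group to the alkyne carbon remote from chloride and give the 1,1-disubstituted allene, the carbamate and the internal alkyne being inert at this temperature; no stereocentre is formed.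

Step 4
Reactants: 6 methyl (but-2-yn-1-yl)(2-methylbuta-2,3-dien-1-yl)carbamate
Product: 7 methyl 4,7-dimethyl-6-oxo-1,3,5,6-tetrahydro-2H-cyclopenta[c]pyridine-2-carboxylate
Conditions: [Rh(CO)2Cl]2 (5 mol %), CO (1 atm), toluene, 90 °C
Reagents that add atoms: carbon monoxide, [C-]#[O+]
Why: Monovalent rhodium should couple the alkyne with the distal (C4a=C5) π-bond of the allene by oxidative cyclisation to a rhodacyclopentene, which forms the C4a–C7a bond; CO insertion and reductive elimination then join C5–C6 and C6–C7. The closest known reaction type is the rhodium-catalysed allenic Pauson–Khand (2+2+1) cycloaddition of nitrogen-tethered allenynes to 4-alkylidenecyclopentenones. The six-membered ring closes by C–C bond formation between the internal alkyne carbon and the central allene carbon, the proximal allene double bond ending up endocyclic as C4=C4a, and the five-membered ring closes as the carbonylative annulation of C7, C7a, C4a and C5 around the CO carbon. No stereocentre is created, by design: the product is a flat, achiral dienone that carries every carbon of the bicyclic alcohol. The step needs engagement of the distal and not the proximal allene π-bond, and cyclocarbonylation in place of cycloisomerisation; the first is the inherent preference of this catalyst and is helped by the unsubstituted allene terminus and the fully substituted proximal carbon, the second by the CO atmosphere and the absence of allylic hydrogens on the distal allene carbon.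

Step 5
Reactants: 7 methyl 4,7-dimethyl-6-oxo-1,3,5,6-tetrahydro-2H-cyclopenta[c]pyridine-2-carboxylate
Product: 8 methyl (6R)-6-hydroxy-4,7-dimethyl-1,3,5,6-tetrahydro-2H-cyclopenta[c]pyridine-2-carboxylate
Conditions: (S)-2-methyl-CBS-oxazaborolidine (20 mol %), catecholborane, toluene, −78 °C
Reagents that add atoms: none
Why: Corey–Bakshi–Shibata 1,2-reduction, in which the oxazaborolidine distinguishes the methyl-substituted alkenyl flank (C7, large) from the C5 methylene (small) and delivers hydride to one carbonyl face, should set C6 as R, the only stereocentre.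

Step 6
Reactants: 8 methyl (6R)-6-hydroxy-4,7-dimethyl-1,3,5,6-tetrahydro-2H-cyclopenta[c]pyridine-2-carboxylate
Product: 9 methyl (4R,4aS,6R,7R,7aR)-6-hydroxy-4,7-dimethyloctahydro-2H-cyclopenta[c]pyridine-2-carboxylate
Conditions: [Ir(cod)(PCy3)(py)]PF6 (10 mol %), H2 (10 bar), CH2Cl2, rt
Reagents that add atoms: none
Why: hydroxyl-directed homogeneous hydrogenation, in which iridium bound to the C6 hydroxyl delivers hydrogen to the allylic C7=C7a and the homoallylic C4=C4a tetrasubstituted olefins from the carbinol face, should place H7, H7a, H4a and H4 syn to OH and so fix C4, C4a and C7a in the required absolute sense (C7 is corrected in step 7).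

Step 7
Reactants: 9 methyl (4R,4aS,6R,7R,7aR)-6-hydroxy-4,7-dimethyloctahydro-2H-cyclopenta[c]pyridine-2-carboxylate
Product: 11 methyl (4R,4aS,7S,7aR)-4,7-dimethyl-6-oxooctahydro-2H-cyclopenta[c]pyridine-2-carboxylate, via C7-epimeric ketone 10 (not isolated)
Conditions: Dess–Martin periodinane, CH2Cl2, 0 °C to rt; then DBU (0.2 equiv), toluene, rt
Reagents that add atoms: none
Why: Dess–Martin oxidation followed by base-mediated epimerisation of the enolisable C7 should give the thermodynamically favoured ketone with the C7 methyl trans to the C7a–C1 bond, while C4, C4a and C7a are not enolisable and keep their configuration.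

Step 8
Reactants: 11 methyl (4R,4aS,7S,7aR)-4,7-dimethyl-6-oxooctahydro-2H-cyclopenta[c]pyridine-2-carboxylate
Product: 12 (4R,4aS,6S,7S,7aR)-2,4,7-trimethyloctahydro-1H-cyclopenta[c]pyridin-6-ol (6-epi-incarvilline)
Conditions: LiAlH4, THF, −78 °C, then reflux
Reagents that add atoms: none
Why: hydride reduction in which LiAlH4 attacks the ketone from the convex face of the cis-fused bicycle (the face of H4a and H7a, away from the piperidine ring) should give the 6S alcohol with hydroxyl trans to the C7 methyl, and on heating the same reagent reduces the methyl carbamate to the N-methyl group.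

Step 9
Reactants: 13 4-iodo-2-methoxyphenol; 14 benzyl bromide
Product: 15 1-(benzyloxy)-4-iodo-2-methoxybenzene
Conditions: K2CO3, DMF, rt
Reagents that add atoms: none
Why: Williamson ether synthesis on the phenoxide; no stereocentre is formed.

Step 10
Reactants: 16 trans-3-(methoxycarbonyl)cyclobutane-1-carboxylic acid; 17 2,3,5,6-tetrafluoro-4-(trifluoromethyl)aniline
Product: 19 methyl trans-3-{[2,3,5,6-tetrafluoro-4-(trifluoromethyl)phenyl]carbamoyl}cyclobutane-1-carboxylate, via acid chloride 18 (not isolated)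
Conditions: (COCl)2, DMF (cat.), CH2Cl2, rt; concentrate; then 17, toluene, 110 °C
Reagents that add atoms: oxalyl chloride, ClC(=O)C(=O)Cl (its chlorine is carried only by 18)
Why: acid chloride formation and base-free acylation of the weakly nucleophilic polyfluoroaniline should give the acidic N-aryl amide without touching the trans relation of the two carboxyl carbons.

Step 11
Reactants: 19 methyl trans-3-{[2,3,5,6-tetrafluoro-4-(trifluoromethyl)phenyl]carbamoyl}cyclobutane-1-carboxylate; 20 1-(benzyloxy)-4-iodobenzene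
Product: 21 methyl 2-[4-(benzyloxy)phenyl]-3-{[2,3,5,6-tetrafluoro-4-(trifluoromethyl)phenyl]carbamoyl}cyclobutane-1-carboxylate (aryl cis to the amide, trans to the ester; single enantiomer as in the SMILES)
Conditions: Pd(OAc)2 (10 mol %), chiral acetyl-protected aminomethyl oxazoline ligand from tert-leucine (20 mol %), Ag2CO3, HFIP, 80 °C
Reagents that add atoms: none
Why: enantioselective amide-directed β-methylene C(sp3)–H arylation on a divalent/tetravalent palladium cycle, in which cyclopalladation is only possible cis to the amide so the aryl group enters cis to the carboxamide and trans to the ester, while the chiral ligand selects one of the two enantiotopic methylenes and thereby fixes the absolute configuration of all three ring stereocentres.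

Step 12
Reactants: 21 methyl 2-[4-(benzyloxy)phenyl]-3-{[2,3,5,6-tetrafluoro-4-(trifluoromethyl)phenyl]carbamoyl}cyclobutane-1-carboxylate
Product: 22 2-[4-(benzyloxy)phenyl]-3-{[2,3,5,6-tetrafluoro-4-(trifluoromethyl)phenyl]carbamoyl}cyclobutane-1-carboxylic acid (aryl cis to the amide, trans to the acid)
Conditions: LiOH, THF/H2O, 0 °C to rt; then 1 M HCl
Reagents that add atoms: lithium hydroxide, [Li+].[OH-]
Why: saponification of the methyl ester, with the anilide protected as its amidate and the ester carbon already in its more stable arrangement trans to the aryl group, should proceed without epimerisation.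

Step 13
Reactants: 22 2-[4-(benzyloxy)phenyl]-3-{[2,3,5,6-tetrafluoro-4-(trifluoromethyl)phenyl]carbamoyl}cyclobutane-1-carboxylic acid; 23 2-(methylsulfanyl)aniline
Product: 24 2-[4-(benzyloxy)phenyl]-N1-[2-(methylsulfanyl)phenyl]-N3-[2,3,5,6-tetrafluoro-4-(trifluoromethyl)phenyl]cyclobutane-1,3-dicarboxamide (aryl trans to the C1 amide, cis to the C3 amide)
Conditions: EDC (free base), HOBt (cat.), CH2Cl2, rt
Reagents that add atoms: none
Why: carbodiimide amide coupling installs the bidentate N,S directing group on the carboxyl that is trans to the first aryl group; no stereocentre is touched.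

Step 14
Reactants: 24 2-[4-(benzyloxy)phenyl]-N1-[2-(methylsulfanyl)phenyl]-N3-[2,3,5,6-tetrafluoro-4-(trifluoromethyl)phenyl]cyclobutane-1,3-dicarboxamide; 15 1-(benzyloxy)-4-iodo-2-methoxybenzene
Product: 25 (1α,2α,3β,4β)-2-[4-(benzyloxy)-3-methoxyphenyl]-4-[4-(benzyloxy)phenyl]-N1-[2-(methylsulfanyl)phenyl]-N3-[2,3,5,6-tetrafluoro-4-(trifluoromethyl)phenyl]cyclobutane-1,3-dicarboxamide (single enantiomer as in the SMILES)
Conditions: Pd(OAc)2 (15 mol %), Ag2CO3, PivOH, HFIP, 90 °C
Reagents that add atoms: none
Why: auxiliary-directed C(sp3)–H arylation through a five-membered N,S-chelated palladacycle cleaves the C–H bond of the only methylene that is cis to the bidentate amide, so the second aryl group enters cis to that amide and trans to the first aryl group; the monodentate polyfluoroanilide is outcompeted by the chelating auxiliary and the methine C–H is not activated.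

Step 15
Reactants: 25 (1α,2α,3β,4β)-2-[4-(benzyloxy)-3-methoxyphenyl]-4-[4-(benzyloxy)phenyl]-N1-[2-(methylsulfanyl)phenyl]-N3-[2,3,5,6-tetrafluoro-4-(trifluoromethyl)phenyl]cyclobutane-1,3-dicarboxamide
Product: 27 (1α,2α,3β,4β)-2-[4-(benzyloxy)-3-methoxyphenyl]-4-[4-(benzyloxy)phenyl]cyclobutane-1,3-dicarboxylic acid (single enantiomer as in the SMILES), via bis-Boc imide 26 (not isolated)
Conditions: Boc2O, DMAP, MeCN, 60 °C; concentrate; then LiOH, H2O2, THF/H2O, 0 °C; Na2SO3; 1 M HCl
Reagents that add atoms: di-tert-butyl dicarbonate, CC(C)(C)OC(=O)OC(=O)OC(C)(C)C (Boc groups carried only by 26); hydrogen peroxide, OO (as LiOOH, source of the carboxyl OH oxygen)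
Why: N-Boc activation turns both secondary anilides into twisted imides that lithium hydroperoxide cleaves at the acyl carbon at 0 °C, conditions under which the α-stereocentres should not epimerise.

Step 16
Reactants: 27 (1α,2α,3β,4β)-2-[4-(benzyloxy)-3-methoxyphenyl]-4-[4-(benzyloxy)phenyl]cyclobutane-1,3-dicarboxylic acid; 12 6-epi-incarvilline (2.4 equiv)
Product: 28 bis[(4R,4aS,6R,7S,7aR)-2,4,7-trimethyloctahydro-1H-cyclopenta[c]pyridin-6-yl] (1α,2α,3β,4β)-2-[4-(benzyloxy)-3-methoxyphenyl]-4-[4-(benzyloxy)phenyl]cyclobutane-1,3-dicarboxylate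
Conditions: PPh3, DIAD, THF, 0 °C to rt
Reagents that add atoms: none
Why: double Mitsunobu esterification, in which each activated secondary alcohol is displaced by carboxylate with inversion, converts 6S into the 6R configuration of the target at both C6 centres and leaves the cyclobutane stereocentres untouched.

Step 17
Reactants: 28 bis[(4R,4aS,6R,7S,7aR)-2,4,7-trimethyloctahydro-1H-cyclopenta[c]pyridin-6-yl] (1α,2α,3β,4β)-2-[4-(benzyloxy)-3-methoxyphenyl]-4-[4-(benzyloxy)phenyl]cyclobutane-1,3-dicarboxylate
Product: 29 bis[(4R,4aS,6R,7S,7aR)-2,4,7-trimethyloctahydro-1H-cyclopenta[c]pyridin-6-yl] (1α,2α,3β,4β)-2-(4-hydroxy-3-methoxyphenyl)-4-(4-hydroxyphenyl)cyclobutane-1,3-dicarboxylate (CNP0331906.2)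
Conditions: H2 (1 atm), Pd/C, MeOH/EtOAc, rt
Reagents that add atoms: none
Why: hydrogenolysis of the two benzyl aryl ethers over palladium on carbon should free both phenols while the esters, the tertiary amines and the cyclobutane remain intact; no stereocentre is affected.

## Compound list

1 | but-2-yn-1-amine hydrochloride | CC#CCN.Cl | starting material
2 | methyl chloroformate | COC(=O)Cl | starting material
3 | methyl but-2-yn-1-ylcarbamate | CC#CCNC(=O)OC | intermediate
4 | 1,4-dichlorobut-2-yne | ClCC#CCCl | starting material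
5 | methyl (but-2-yn-1-yl)(4-chlorobut-2-yn-1-yl)carbamate | CC#CCN(CC#CCCl)C(=O)OC | intermediate
6 | methyl (but-2-yn-1-yl)(2-methylbuta-2,3-dien-1-yl)carbamate | CC#CCN(CC(C)=C=C)C(=O)OC | intermediate
7 | methyl 4,7-dimethyl-6-oxo-1,3,5,6-tetrahydro-2H-cyclopenta[c]pyridine-2-carboxylate | COC(=O)N1CC(C)=C2CC(=O)C(C)=C2C1 | intermediate
8 | methyl (6R)-6-hydroxy-4,7-dimethyl-1,3,5,6-tetrahydro-2H-cyclopenta[c]pyridine-2-carboxylate | O[C@@H]1CC2=C(C)CN(C(=O)OC)CC2=C1C | intermediate
9 | methyl (4R,4aS,6R,7R,7aR)-6-hydroxy-4,7-dimethyloctahydro-2H-cyclopenta[c]pyridine-2-carboxylate | O[C@@H]1C[C@@H]2[C@@H](CN(C(=O)OC)C[C@@H]2C)[C@H]1C | intermediate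
10 | methyl (4R,4aS,7R,7aR)-4,7-dimethyl-6-oxooctahydro-2H-cyclopenta[c]pyridine-2-carboxylate | O=C1C[C@@H]2[C@@H](CN(C(=O)OC)C[C@@H]2C)[C@H]1C | intermediate (not isolated)
11 | methyl (4R,4aS,7S,7aR)-4,7-dimethyl-6-oxooctahydro-2H-cyclopenta[c]pyridine-2-carboxylate | O=C1C[C@@H]2[C@@H](CN(C(=O)OC)C[C@@H]2C)[C@@H]1C | intermediate
12 | (4R,4aS,6S,7S,7aR)-2,4,7-trimethyloctahydro-1H-cyclopenta[c]pyridin-6-ol (6-epi-incarvilline) | O[C@H]1C[C@@H]2[C@@H](CN(C)C[C@@H]2C)[C@@H]1C | intermediate
13 | 4-iodo-2-methoxyphenol | COc1cc(I)ccc1O | starting material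
14 | benzyl bromide | BrCc1ccccc1 | starting material
15 | 1-(benzyloxy)-4-iodo-2-methoxybenzene | COc1cc(I)ccc1OCc1ccccc1 | intermediate
16 | trans-3-(methoxycarbonyl)cyclobutane-1-carboxylic acid | OC(=O)[C@@H]1C[C@@H](C(=O)OC)C1 | starting material
17 | 2,3,5,6-tetrafluoro-4-(trifluoromethyl)aniline | Nc1c(F)c(F)c(C(F)(F)F)c(F)c1F | starting material
18 | methyl trans-3-(chlorocarbonyl)cyclobutane-1-carboxylate | ClC(=O)[C@@H]1C[C@@H](C(=O)OC)C1 | intermediate (not isolated)
19 | methyl trans-3-{[2,3,5,6-tetrafluoro-4-(trifluoromethyl)phenyl]carbamoyl}cyclobutane-1-carboxylate | COC(=O)[C@@H]1C[C@@H](C(=O)Nc2c(F)c(F)c(C(F)(F)F)c(F)c2F)C1 | intermediate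
20 | 1-(benzyloxy)-4-iodobenzene | Ic1ccc(OCc2ccccc2)cc1 | starting material
21 | methyl 2-[4-(benzyloxy)phenyl]-3-{[2,3,5,6-tetrafluoro-4-(trifluoromethyl)phenyl]carbamoyl}cyclobutane-1-carboxylate (1,2-trans, 2,3-cis) | C1[C@H](C(=O)Nc2c(F)c(F)c(C(F)(F)F)c(F)c2F)[C@H](c2ccc(OCc3ccccc3)cc2)[C@H]1C(=O)OC | intermediate
22 | 2-[4-(benzyloxy)phenyl]-3-{[2,3,5,6-tetrafluoro-4-(trifluoromethyl)phenyl]carbamoyl}cyclobutane-1-carboxylic acid (1,2-trans, 2,3-cis) | C1[C@H](C(=O)Nc2c(F)c(F)c(C(F)(F)F)c(F)c2F)[C@H](c2ccc(OCc3ccccc3)cc2)[C@H]1C(=O)O | intermediate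
23 | 2-(methylsulfanyl)aniline | CSc1ccccc1N | starting material
24 | 2-[4-(benzyloxy)phenyl]-N1-[2-(methylsulfanyl)phenyl]-N3-[2,3,5,6-tetrafluoro-4-(trifluoromethyl)phenyl]cyclobutane-1,3-dicarboxamide (1,2-trans, 2,3-cis) | C1[C@H](C(=O)Nc2c(F)c(F)c(C(F)(F)F)c(F)c2F)[C@H](c2ccc(OCc3ccccc3)cc2)[C@H]1C(=O)Nc1ccccc1SC | intermediate
25 | (1α,2α,3β,4β)-2-[4-(benzyloxy)-3-methoxyphenyl]-4-[4-(benzyloxy)phenyl]-N1-[2-(methylsulfanyl)phenyl]-N3-[2,3,5,6-tetrafluoro-4-(trifluoromethyl)phenyl]cyclobutane-1,3-dicarboxamide | COc1cc([C@H]2[C@H](C(=O)Nc3c(F)c(F)c(C(F)(F)F)c(F)c3F)[C@H](c3ccc(OCc4ccccc4)cc3)[C@H]2C(=O)Nc2ccccc2SC)ccc1OCc1ccccc1 | intermediate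
26 | bis(N-tert-butoxycarbonyl) imide of 25 | COc1cc([C@H]2[C@H](C(=O)N(C(=O)OC(C)(C)C)c3c(F)c(F)c(C(F)(F)F)c(F)c3F)[C@H](c3ccc(OCc4ccccc4)cc3)[C@H]2C(=O)N(C(=O)OC(C)(C)C)c2ccccc2SC)ccc1OCc1ccccc1 | intermediate (not isolated)
27 | (1α,2α,3β,4β)-2-[4-(benzyloxy)-3-methoxyphenyl]-4-[4-(benzyloxy)phenyl]cyclobutane-1,3-dicarboxylic acid | COc1cc([C@H]2[C@H](C(=O)O)[C@H](c3ccc(OCc4ccccc4)cc3)[C@H]2C(=O)O)ccc1OCc1ccccc1 | intermediate
28 | bis[(4R,4aS,6R,7S,7aR)-2,4,7-trimethyloctahydro-1H-cyclopenta[c]pyridin-6-yl] ester of 27 | COc1cc([C@H]2[C@H](C(=O)O[C@@H]3C[C@@H]4[C@@H](CN(C)C[C@@H]4C)[C@@H]3C)[C@H](c3ccc(OCc4ccccc4)cc3)[C@H]2C(=O)O[C@@H]2C[C@@H]3[C@@H](CN(C)C[C@@H]3C)[C@@H]2C)ccc1OCc1ccccc1 | intermediate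
29 | CNP0331906.2, bis[(4R,4aS,6R,7S,7aR)-2,4,7-trimethyloctahydro-1H-cyclopenta[c]pyridin-6-yl] (1α,2α,3β,4β)-2-(4-hydroxy-3-methoxyphenyl)-4-(4-hydroxyphenyl)cyclobutane-1,3-dicarboxylate | COc1cc([C@H]2[C@H](C(=O)O[C@@H]3C[C@@H]4[C@@H](CN(C)C[C@@H]4C)[C@@H]3C)[C@H](c3ccc(O)cc3)[C@H]2C(=O)O[C@@H]2C[C@@H]3[C@@H](CN(C)C[C@@H]3C)[C@@H]2C)ccc1O | target

## Summary and risks

Total step count: 17. Longest linear sequence: 10 steps (steps 1 to 8, then 16 and 17).

Steps most likely to fail, in order of risk:

**Step 6 (directed hydrogenation).** The doubly allylic alcohol may ionise and dehydrate under the acidic iridium hydride conditions, the second tetrasubstituted olefin may be reduced incompletely, or olefin isomerisation may erode facial control. The fallback moves facial control from coordination to shielding and sets out from 7. Reduction with the antipodal (R)-oxazaborolidine should give methyl (6S)-6-hydroxy-4,7-dimethyl-1,3,5,6-tetrahydro-2H-cyclopenta[c]pyridine-2-carboxylate F1. Silylation (TBSCl, imidazole, DMF) gives its tert-butyldimethylsilyl ether F2. Heterogeneous hydrogenation (H2, Rh/Al2O3 or Pd/C, EtOAc) is expected to add all four hydrogens to the face remote from the silyloxy group and give the saturated silyl ether F3. TBAF then frees methyl (4R,4aS,6S,7R,7aR)-6-hydroxy-4,7-dimethyloctahydro-2H-cyclopenta[c]pyridine-2-carboxylate F4, whose oxidation and epimerisation under the conditions of step 7 passes through 10 and comes back to the route at 11.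

**Step 11 (enantioselective C–H arylation).** Discrimination of the two enantiotopic methylenes may be insufficient on this α-hydrogen cyclobutane with its remote ester, and a second arylation at the other methylene may compete. The fallback replaces asymmetric catalysis by resolution and sets out from 19. The same arylation run with achiral N-acetylglycine as ligand and the aryl iodide as limiting reagent should give racemic methyl 2-[4-(benzyloxy)phenyl]-3-{[2,3,5,6-tetrafluoro-4-(trifluoromethyl)phenyl]carbamoyl}cyclobutane-1-carboxylate F5. Saponification as in step 12 gives the racemic acid F6, which is resolved by crystallisation of its salt with one enantiomer of 1-phenylethylamine (or by chromatography on a chiral stationary phase); the fallback comes back to the route at 22.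

**Step 4 (allenic Pauson–Khand reaction).** The catalyst may engage the proximal allene π-bond, or the allenyne may oligomerise faster than it is carbonylated. The fallback uses an alkene instead of an allene as the ene partner and sets out from 1. The free amine opens 2-methyl-2-vinyloxirane at its CH2 terminus (EtOH, 60 °C) to give racemic 1-[(but-2-yn-1-yl)amino]-2-methylbut-3-en-2-ol F7. N-acylation with methyl chloroformate gives methyl (but-2-yn-1-yl)(2-hydroxy-2-methylbut-3-en-1-yl)carbamate F8. A classical Pauson–Khand reaction mediated by Co2(CO)8 (zerovalent cobalt, N-methylmorpholine N-oxide as promoter) closes the same two rings to methyl 4-hydroxy-4,7-dimethyl-6-oxo-1,3,4,4a,5,6-hexahydro-2H-cyclopenta[c]pyridine-2-carboxylate F9, as a stereoisomer mixture of no consequence. Acid-catalysed dehydration of the tertiary alcohol into conjugation (TsOH, toluene, 80 °C) removes both stereocentres, and the fallback comes back to the route at 7.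

## Further compounds

F1 | step 6 | methyl (6S)-6-hydroxy-4,7-dimethyl-1,3,5,6-tetrahydro-2H-cyclopenta[c]pyridine-2-carboxylate | O[C@H]1CC2=C(C)CN(C(=O)OC)CC2=C1C
F2 | step 6 | methyl (6S)-6-[(tert-butyldimethylsilyl)oxy]-4,7-dimethyl-1,3,5,6-tetrahydro-2H-cyclopenta[c]pyridine-2-carboxylate | CC(C)(C)[Si](C)(C)O[C@H]1CC2=C(C)CN(C(=O)OC)CC2=C1C
F3 | step 6 | methyl (4R,4aS,6S,7R,7aR)-6-[(tert-butyldimethylsilyl)oxy]-4,7-dimethyloctahydro-2H-cyclopenta[c]pyridine-2-carboxylate | CC(C)(C)[Si](C)(C)O[C@H]1C[C@@H]2[C@@H](CN(C(=O)OC)C[C@@H]2C)[C@H]1C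
F4 | step 6 | methyl (4R,4aS,6S,7R,7aR)-6-hydroxy-4,7-dimethyloctahydro-2H-cyclopenta[c]pyridine-2-carboxylate | O[C@H]1C[C@@H]2[C@@H](CN(C(=O)OC)C[C@@H]2C)[C@H]1C
F5 | step 11 | racemic methyl 2-[4-(benzyloxy)phenyl]-3-{[2,3,5,6-tetrafluoro-4-(trifluoromethyl)phenyl]carbamoyl}cyclobutane-1-carboxylate (1,2-trans, 2,3-cis; both enantiomers) | C1[C@H](C(=O)Nc2c(F)c(F)c(C(F)(F)F)c(F)c2F)[C@H](c2ccc(OCc3ccccc3)cc2)[C@H]1C(=O)OC.C1[C@@H](C(=O)Nc2c(F)c(F)c(C(F)(F)F)c(F)c2F)[C@@H](c2ccc(OCc3ccccc3)cc2)[C@@H]1C(=O)OC
F6 | step 11 | racemic 2-[4-(benzyloxy)phenyl]-3-{[2,3,5,6-tetrafluoro-4-(trifluoromethyl)phenyl]carbamoyl}cyclobutane-1-carboxylic acid (1,2-trans, 2,3-cis; both enantiomers) | C1[C@H](C(=O)Nc2c(F)c(F)c(C(F)(F)F)c(F)c2F)[C@H](c2ccc(OCc3ccccc3)cc2)[C@H]1C(=O)O.C1[C@@H](C(=O)Nc2c(F)c(F)c(C(F)(F)F)c(F)c2F)[C@@H](c2ccc(OCc3ccccc3)cc2)[C@@H]1C(=O)O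
F7 | step 4 | racemic 1-[(but-2-yn-1-yl)amino]-2-methylbut-3-en-2-ol | CC#CCNCC(C)(O)C=C
F8 | step 4 | racemic methyl (but-2-yn-1-yl)(2-hydroxy-2-methylbut-3-en-1-yl)carbamate | CC#CCN(CC(C)(O)C=C)C(=O)OC
F9 | step 4 | methyl 4-hydroxy-4,7-dimethyl-6-oxo-1,3,4,4a,5,6-hexahydro-2H-cyclopenta[c]pyridine-2-carboxylate (stereoisomer mixture) | COC(=O)N1CC(C)(O)C2CC(=O)C(C)=C2C1
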